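**Strategy**

Leprolomin is cut inside ring A, not at the diaryl ether. With ring A numbered from its acetyl-bearing carbon (C1; C2 OH, C3 Me, C4 OMe, C5 H, C6 O-aryl), C6 and C1 are taken as the two carbons of a push-pull alkyne, a ring B aryloxy butynone, and C2–C5 as a silyl vinylketene acetal made from methyl 2-methylacetoacetate. One regiocontrolled (4+2) benzannulation forms the C5–C6 and C1–C2 bonds, closes ring A around the already installed, crowded ether oxygen and, after loss of methanol, sets all five ring A substituents. Ring B enters as a dibenzyl-protected phenol from 2-methylphloroglucinol; its acetyl group is added last.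

Key step: step 9

Assumption: enol ether 16 and diene 18 are used whatever their double-bond geometry, since both elements vanish on aromatisation. Ring B keeps benzyl ethers (inert to n-BuLi and to the diene, removed under neutral conditions) and receives its acetyl group only at the end, because a ring B ketone would not survive the acetylide chemistry.

**Route**

Step 1
Reactants: 1 2-methylphloroglucinol (2-methylbenzene-1,3,5-triol)
Product: 3 2,4,6-trihydroxy-3-methylbenzaldehyde, via aryl iminium chloride 2 (not isolated)
Conditions: POCl3, DMF, EtOAc, 0 °C to rt; then H2O, 50 °C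
Reagents that add atoms: N,N-dimethylformamide CN(C)C=O; water O
Why: Vilsmeier–Haack formylation; the chloroiminium ion attacks one of the two equivalent free positions of the phloroglucinol, and the iminium group of 2 protects the ring against a second formylation until hydrolysis.

Step 2
Reactants: 3 2,4,6-trihydroxy-3-methylbenzaldehyde
Product: 4 2,6-dihydroxy-4-methoxy-3-methylbenzaldehyde
Conditions: MeI (1.0 equiv), K2CO3 (1.0 equiv), acetone, 0 °C to rt
Reagents that add atoms: iodomethane CI
Why: Williamson etherification with limiting base and electrophile; the 4-hydroxyl, para to the formyl group and outside its hydrogen bond, is the most acidic and most accessible phenol, whereas the two ortho hydroxyls are damped by hydrogen bonding to the aldehyde.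

Step 3
Reactants: 4 2,6-dihydroxy-4-methoxy-3-methylbenzaldehyde
Product: 5 2,6-bis(benzyloxy)-4-methoxy-3-methylbenzaldehyde
Conditions: BnBr (2.4 equiv), K2CO3 (3 equiv), DMF, 60 °C
Reagents that add atoms: benzyl bromide BrCc1ccccc1
Why: Williamson etherification; excess base in a dipolar aprotic solvent with gentle heating overcomes the hydrogen bonding of the two remaining phenols and alkylates both on oxygen.

Step 4
Reactants: 5 2,6-bis(benzyloxy)-4-methoxy-3-methylbenzaldehyde
Product: 7 2,6-bis(benzyloxy)-4-methoxy-3-methylphenol, via aryl formate 6 (not isolated)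
Conditions: mCPBA, CH2Cl2, 0 °C to rt; then cat. K2CO3, MeOH, rt, under N2
Reagents that add atoms: 3-chloroperoxybenzoic acid OOC(=O)c1cccc(Cl)c1
Why: Dakin-type Baeyer–Villiger oxidation; the electron-rich trioxygenated aryl group migrates in preference to hydride, and mild methanolysis of formate 6 frees the phenol without touching the benzyl or methyl ethers.

Step 5
Reactants: 7 2,6-bis(benzyloxy)-4-methoxy-3-methylphenol; 8 trichloroethylene
Product: 9 1,3-bis(benzyloxy)-2-{[(E)-1,2-dichloroethenyl]oxy}-5-methoxy-4-methylbenzene
Conditions: K2CO3, DMF, 70 °C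
Reagents that add atoms: none
Why: Base-mediated addition–elimination on trichloroethylene (dichloroacetylene formed in situ, anti addition of the phenoxide), the established entry to (E)-1,2-dichlorovinyl aryl ethers, puts a two-carbon unit on the hindered oxygen while that oxygen still has only one aryl partner.

Step 6
Reactants: 9 1,3-bis(benzyloxy)-2-{[(E)-1,2-dichloroethenyl]oxy}-5-methoxy-4-methylbenzene; 10 N-methoxy-N-methylacetamide
Product: 13 4-[2,6-bis(benzyloxy)-4-methoxy-3-methylphenoxy]but-3-yn-2-one, via lithium aryloxyacetylide 11 (not isolated), via tetrahedral lithium adduct 12 (not isolated)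
Conditions: n-BuLi (2.1 equiv), THF, −78 to −40 °C; then 10, −78 to −20 °C; cold sat. aq NH4Cl
Reagents that add atoms: none
Why: Two equivalents of n-BuLi effect dehydrochlorination and chlorine–lithium exchange to acetylide 11, which adds once to the amide because chelated adduct 12 collapses to the ketone only on quench (Weinreb ketone synthesis).

Step 7
Reactants: 14 methyl 2-methylacetoacetate (methyl 2-methyl-3-oxobutanoate)
Product: 16 methyl (2E)-3-methoxy-2-methylbut-2-enoate, via dimethyl ketal 15 (not isolated)
Conditions: HC(OMe)3, cat. H2SO4, rt; then quinoline, distil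
Reagents that add atoms: trimethyl orthoformate COC(OC)OC
Why: Acid-catalysed ketalisation by the orthoformate followed by loss of methanol gives the conjugated β-methoxy enoate (enol ether formation), driven by conjugation with the ester.

Step 8
Reactants: 16 methyl (2E)-3-methoxy-2-methylbut-2-enoate
Product: 18 [(1,3-dimethoxy-2-methylbuta-1,3-dien-1-yl)oxy]trimethylsilane, via lithium dienolate 17 (not isolated)
Conditions: LiN(iPr)2, THF, −78 °C; Me3SiCl, −78 °C to rt; distil
Reagents that add atoms: chlorotrimethylsilane C[Si](C)(C)Cl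
Why: Kinetic γ-deprotonation of the vinylogous carbonate and O-silylation of the extended dienolate (silyl ketene acetal formation) is the standard preparation of 1,1,3-trioxygenated butadienes.

Step 9
Reactants: 13 4-[2,6-bis(benzyloxy)-4-methoxy-3-methylphenoxy]but-3-yn-2-one; 18 [(1,3-dimethoxy-2-methylbuta-1,3-dien-1-yl)oxy]trimethylsilane
Product: 21 1-{6-[2,6-bis(benzyloxy)-4-methoxy-3-methylphenoxy]-2-hydroxy-4-methoxy-3-methylphenyl}ethan-1-one, via cyclohexadiene cycloadduct 19 (not isolated), via aryl silyl ether 20 (not isolated)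
Conditions: 18 (2.5 equiv), PhMe, 0 to 60 °C; then 1 M HCl, THF, rt
Reagents that add atoms: none
Why: Proposed new method: the CH2 terminus of 18, made nucleophilic by the 3-methoxy group and both ketene acetal oxygens, should add to the aryloxy-bearing alkyne carbon of 13 in the manner of a vinylogous Mukaiyama–Michael addition, and the allenolate so formed closes onto the oxocarbenium carbon, an asynchronous (4+2) cycloaddition that gives cyclohexa-1,4-diene 19. The closest known reaction type is the Diels–Alder benzannulation of 1,1,3-trioxygenated butadienes with acetylenic ketones and esters, which has not been extended to an alkyne that carries an aryloxy donor. Ring A is closed as a six-membered carbocycle by intermolecular (4+2) union, the C5–C6 and C1–C2 bonds being made in one operation; 19 then loses methanol across C2 and C5 to aryl silyl ether 20, and dilute acid frees the hydrogen-bonded C2 phenol. No stereocentre is created in 21, the ketal carbon of 19 being destroyed on aromatisation. The selectivity required is regiochemical and is secured by polarity, because the acetyl group and the ether oxygen both mark the O-aryl carbon of 13 as the electrophilic Michael terminus, which pairs with the largest HOMO coefficient of the diene at its CH2 end and so places the acetyl group between ether and hydroxyl. An aryl ynol ether has no β-hydrogen for retro-ene loss of a ketene, so 13 should tolerate the gentle heating that its lowered dienophilicity may demand.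

Step 10
Reactants: 21 1-{6-[2,6-bis(benzyloxy)-4-methoxy-3-methylphenoxy]-2-hydroxy-4-methoxy-3-methylphenyl}ethan-1-one
Product: 22 1-[6-(2,6-dihydroxy-4-methoxy-3-methylphenoxy)-2-hydroxy-4-methoxy-3-methylphenyl]ethan-1-one
Conditions: H2 (1 atm), 10% Pd/C, EtOAc–MeOH, rt
Reagents that add atoms: none
Why: Hydrogenolysis of benzyl aryl ethers over Pd/C at atmospheric pressure; the hydrogen-bonded aryl ketone, the diaryl ether and the methyl ethers should be inert under these conditions.

Step 11
Reactants: 22 1-[6-(2,6-dihydroxy-4-methoxy-3-methylphenoxy)-2-hydroxy-4-methoxy-3-methylphenyl]ethan-1-one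
Product: 24 leprolomin, via bis-difluoroboron chelate 23 (not isolated)
Conditions: Ac2O (1.5 equiv), BF3·OEt2, 1,4-dioxane, rt to 50 °C; then aq NaOAc, MeOH, 60 °C
Reagents that add atoms: acetic anhydride CC(=O)OC(C)=O
Why: BF3-mediated Friedel–Crafts acylation; ring B, a phloroglucinol-type ring whose single open carbon is ortho or para to three oxygens, is far more nucleophilic than ring A, which is switched off as its difluoroboron chelate, and the hydrolytic work-up cleaves chelate 23 and any aryl acetate.

**Compound list**

1 | 2-methylphloroglucinol (2-methylbenzene-1,3,5-triol) | Cc1c(O)cc(O)cc1O | starting material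
2 | N-[(2,4,6-trihydroxy-3-methylphenyl)methylidene]-N-methylmethanaminium chloride (aryl iminium chloride) | C[N+](C)=Cc1c(O)cc(O)c(C)c1O.[Cl-] | intermediate (not isolated)
3 | 2,4,6-trihydroxy-3-methylbenzaldehyde | Cc1c(O)cc(O)c(C=O)c1O | intermediate
4 | 2,6-dihydroxy-4-methoxy-3-methylbenzaldehyde | COc1cc(O)c(C=O)c(O)c1C | intermediate
5 | 2,6-bis(benzyloxy)-4-methoxy-3-methylbenzaldehyde | COc1cc(OCc2ccccc2)c(C=O)c(OCc2ccccc2)c1C | intermediate
6 | 2,6-bis(benzyloxy)-4-methoxy-3-methylphenyl formate | COc1cc(OCc2ccccc2)c(OC=O)c(OCc2ccccc2)c1C | intermediate (not isolated)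
7 | 2,6-bis(benzyloxy)-4-methoxy-3-methylphenol | COc1cc(OCc2ccccc2)c(O)c(OCc2ccccc2)c1C | intermediate
8 | trichloroethylene (1,1,2-trichloroethene) | ClC=C(Cl)Cl | starting material
9 | 1,3-bis(benzyloxy)-2-{[(E)-1,2-dichloroethenyl]oxy}-5-methoxy-4-methylbenzene | COc1cc(OCc2ccccc2)c(O/C(Cl)=C\Cl)c(OCc2ccccc2)c1C | intermediate
10 | N-methoxy-N-methylacetamide | CC(=O)N(C)OC | starting material
11 | lithium [2,6-bis(benzyloxy)-4-methoxy-3-methylphenoxy]ethynide | [Li+].[C-]#COc1c(OCc2ccccc2)c(C)c(OC)cc1OCc1ccccc1 | intermediate (not isolated)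
12 | lithium 4-[2,6-bis(benzyloxy)-4-methoxy-3-methylphenoxy]-2-[methoxy(methyl)amino]but-3-yn-2-olate (racemic) | [Li+].CC([O-])(N(C)OC)C#COc1c(OCc2ccccc2)c(C)c(OC)cc1OCc1ccccc1 | intermediate (not isolated)
13 | 4-[2,6-bis(benzyloxy)-4-methoxy-3-methylphenoxy]but-3-yn-2-one | CC(=O)C#COc1c(OCc2ccccc2)c(C)c(OC)cc1OCc1ccccc1 | intermediate
14 | methyl 2-methylacetoacetate (methyl 2-methyl-3-oxobutanoate) | CC(=O)C(C)C(=O)OC | starting material
15 | methyl 3,3-dimethoxy-2-methylbutanoate (racemic) | COC(C)(OC)C(C)C(=O)OC | intermediate (not isolated)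
16 | methyl (2E)-3-methoxy-2-methylbut-2-enoate | CO/C(C)=C(\C)C(=O)OC | intermediate
17 | lithium 1,3-dimethoxy-2-methylbuta-1,3-dien-1-olate | [Li+].C=C(OC)C(C)=C(OC)[O-] | intermediate (not isolated)
18 | [(1,3-dimethoxy-2-methylbuta-1,3-dien-1-yl)oxy]trimethylsilane (mixture of ketene acetal isomers) | C=C(OC)C(C)=C(OC)O[Si](C)(C)C | intermediate
19 | 1-{2-[2,6-bis(benzyloxy)-4-methoxy-3-methylphenoxy]-4,6-dimethoxy-5-methyl-6-[(trimethylsilyl)oxy]cyclohexa-1,4-dien-1-yl}ethan-1-one (racemic) | COC1=C(C)C(OC)(O[Si](C)(C)C)C(C(C)=O)=C(Oc2c(OCc3ccccc3)c(C)c(OC)cc2OCc2ccccc2)C1 | intermediate (not isolated)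
20 | 1-{6-[2,6-bis(benzyloxy)-4-methoxy-3-methylphenoxy]-4-methoxy-3-methyl-2-[(trimethylsilyl)oxy]phenyl}ethan-1-one | COc1cc(Oc2c(OCc3ccccc3)c(C)c(OC)cc2OCc2ccccc2)c(C(C)=O)c(O[Si](C)(C)C)c1C | intermediate (not isolated)
21 | 1-{6-[2,6-bis(benzyloxy)-4-methoxy-3-methylphenoxy]-2-hydroxy-4-methoxy-3-methylphenyl}ethan-1-one | COc1cc(Oc2c(OCc3ccccc3)c(C)c(OC)cc2OCc2ccccc2)c(C(C)=O)c(O)c1C | intermediate
22 | 1-[6-(2,6-dihydroxy-4-methoxy-3-methylphenoxy)-2-hydroxy-4-methoxy-3-methylphenyl]ethan-1-one | COc1cc(Oc2c(O)c(C)c(OC)cc2O)c(C(C)=O)c(O)c1C | intermediate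
23 | bis(difluoroboron) chelate of leprolomin (each acetyl oxygen and its ortho phenoxide bound to one BF2) | CC1=[O+][B-](F)(F)Oc2c(C)c(OC)cc(Oc3c(O)c(C)c(OC)c4C(C)=[O+][B-](F)(F)Oc34)c21 | intermediate (not isolated)
24 | leprolomin, 1-[3-(2-acetyl-3-hydroxy-5-methoxy-4-methylphenoxy)-2,4-dihydroxy-6-methoxy-5-methylphenyl]ethan-1-one | COc1cc(Oc2c(O)c(C)c(OC)c(C(C)=O)c2O)c(C(C)=O)c(O)c1C | target

**Step count**

Total: 11 steps. Longest linear sequence: 9 steps (steps 1–6, then 9–11); the diene branch (steps 7 and 8) joins at step 9.

**Steps most likely to fail**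

1. Step 9 (new method). The donor-substituted alkyne may be too weak a dienophile, so that the diene is lost to hydrolysis or oligomerisation before it adds. Alternatively, silicon may migrate after the first C–C bond, leaving an open-chain adduct that does not close ring A. The fallback uses known chemistry, bringing ring A in preformed and making the ether by Ullmann coupling. It sets out from phenol 7. The catalogue bromoarene 5-bromo-1,3-dimethoxy-2-methylbenzene F1, whose two open positions are equivalent, is acetylated (AcCl, TiCl4, CH2Cl2, 0 °C) to 1-(6-bromo-2,4-dimethoxy-3-methylphenyl)ethan-1-one F2. Copper-catalysed Ullmann etherification of 7 with F2 (CuI, picolinic acid, K3PO4, DMSO, 90 °C), assisted by the ortho acetyl group, should give 1-{6-[2,6-bis(benzyloxy)-4-methoxy-3-methylphenoxy]-2,4-dimethoxy-3-methylphenyl}ethan-1-one F3. BCl3 with pentamethylbenzene (CH2Cl2, −78 to 0 °C) should then remove both benzyl groups and the one methyl ether chelated by the acetyl group. The route is rejoined at triol 22.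

2. Step 6. Chlorine–lithium exchange may be incomplete, surplus butyllithium may attack the amide, or the N,O-dimethylhydroxylamine released on quench (or water) may add in conjugate fashion to the push-pull ynone. The fallback sets out from 9. Treatment with n-BuLi and a methanol quench gives the terminal ynol ether 1,3-bis(benzyloxy)-2-(ethynyloxy)-5-methoxy-4-methylbenzene F4. Relithiation with one equivalent of n-BuLi and addition to acetaldehyde gives racemic 4-[2,6-bis(benzyloxy)-4-methoxy-3-methylphenoxy]but-3-yn-2-ol F5. Oxidation with activated MnO2 (CH2Cl2, rt), with no amine nucleophile present, comes back to ynone 13.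

3. Step 2. Site selectivity among three phenols may be lost, with alkylation running on to the ortho hydroxyls. The fallback sets out from 3. Exhaustive methylation (excess MeI, K2CO3, DMF) gives 2,4,6-trimethoxy-3-methylbenzaldehyde F6. AlCl3 (CH2Cl2, reflux) then cleaves the two methyl ethers ortho to the formyl group by chelation, while the para ether, which has no carbonyl neighbour, is kept. The route is rejoined at 4.

**Further compounds**

F1 | step 9 | 5-bromo-1,3-dimethoxy-2-methylbenzene | COc1cc(Br)cc(OC)c1C
F2 | step 9 | 1-(6-bromo-2,4-dimethoxy-3-methylphenyl)ethan-1-one | COc1cc(Br)c(C(C)=O)c(OC)c1C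
F3 | step 9 | 1-{6-[2,6-bis(benzyloxy)-4-methoxy-3-methylphenoxy]-2,4-dimethoxy-3-methylphenyl}ethan-1-one | COc1cc(Oc2c(OCc3ccccc3)c(C)c(OC)cc2OCc2ccccc2)c(C(C)=O)c(OC)c1C
F4 | step 6 | 1,3-bis(benzyloxy)-2-(ethynyloxy)-5-methoxy-4-methylbenzene | C#COc1c(OCc2ccccc2)c(C)c(OC)cc1OCc1ccccc1
F5 | step 6 | 4-[2,6-bis(benzyloxy)-4-methoxy-3-methylphenoxy]but-3-yn-2-ol (racemic) | CC(O)C#COc1c(OCc2ccccc2)c(C)c(OC)cc1OCc1ccccc1
F6 | step 2 | 2,4,6-trimethoxy-3-methylbenzaldehyde | COc1cc(OC)c(C=O)c(OC)c1C
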